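**Retrosynthetic overview**
1. Last bond: the C8–O angelate, by esterification of the 8-hydroxy furanoheliangolide core (late acylation, as in the plant).
2. Core from one acyclic C15 bromo enal ynone in a single operation: C6–C7 allylchromium closure of the ten-membered carbocycle (the umpoled counterpart of the farnesyl cyclization), 6,12-lactonization, then transannular attack of the C10 hydroxyl on C3 of the ynone (a dehydrated 10-hydroxy-1,3-dione) to close the furanone. Ring order: carbocycle, lactone, furanone.
3. Acyclic precursor from C1–C2 bond formation: lithium acetylide of a (Z)-enynal acetal (C2–C6, C15) plus a gamma-lactone as C1 acyl donor (C7–C13), then SN2′ bromination.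
4. Lactone from a Morita–Baylis–Hillman reaction (C7–C11), a catalyst-controlled ketone reduction (C8) and a copper-catalysed pyruvate Mukaiyama aldol (C10).

Assumption: germacrane numbering (C1–C15) is used for atom labels, and (2Z)-3-methylpent-2-en-4-yn-1-ol is taken as commercially available as the pure Z isomer.

**Step 1**
Reactants: 1 1,1-dimethoxypropan-2-one
Product: 2 3,3-dimethoxy-2-(trimethylsilyloxy)prop-1-ene
Conditions: LiN(iPr)2 (1.1 equiv), THF, −78 °C; Me3SiCl, −78 → 0 °C
Reagents that add atoms: chlorotrimethylsilane, C[Si](C)(C)Cl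
Why: Kinetic deprotonation at the unhindered methyl group and O-silylation give the less substituted silyl enol ether (kinetic enolate trapping); no stereocentre is formed.

**Step 2**
Reactants: 2 3,3-dimethoxy-2-(trimethylsilyloxy)prop-1-ene; 3 methyl pyruvate
Product: 5 methyl (2R)-2-hydroxy-5,5-dimethoxy-2-methyl-4-oxopentanoate, via silyl ether 4 (not isolated)
Conditions: Cu(OTf)2 (10 mol %), (R,R)-2,2′-(propane-2,2-diyl)bis(4-tert-butyl-4,5-dihydrooxazole) (11 mol %), THF, −78 °C; then 1 M HCl, THF, 0 °C
Reagents that add atoms: none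
Why: Catalytic enantioselective Mukaiyama aldol addition: methyl pyruvate chelates the square-planar divalent copper bis(oxazoline) complex, the tert-butyl groups shield one ketone face, and the enolsilane attacks the other to set C10 as R (the (S,S) ligand gives the S series); dilute HCl cleaves the silyl ether.

**Step 3**
Reactants: 5 methyl (2R)-2-hydroxy-5,5-dimethoxy-2-methyl-4-oxopentanoate
Product: 7 (3R,5R)-5-(dimethoxymethyl)-3-hydroxy-3-methyloxolan-2-one, via diol ester 6 (not isolated)
Conditions: 2-methyl-CBS-oxazaborolidine (20 mol %) of the enantiomeric series that gives (2R,4R)-6, catecholborane (2.5 equiv), toluene, −78 → −40 °C; MeOH; then PPTS (cat.), toluene, 60 °C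
Reagents that add atoms: none
Why: Corey–Bakshi–Shibata reduction of an alpha-keto acetal, with the branched dimethoxymethyl group in the large-substituent position, sets C8 as R under catalyst control (catecholborane caps the tertiary hydroxyl without leaving a B–H for undirected delivery), and the gamma-hydroxy ester then lactonizes under mild acid.

**Step 4**
Reactants: 7 (3R,5R)-5-(dimethoxymethyl)-3-hydroxy-3-methyloxolan-2-one; 8 methyl acrylate
Product: 10 methyl 2-{hydroxy[(2R,4R)-4-hydroxy-4-methyl-5-oxooxolan-2-yl]methyl}prop-2-enoate (both carbinol epimers), via lactone aldehyde 9 (not isolated)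
Conditions: TFA/H2O (9:1), 0 °C; evaporate; then methyl acrylate (5 equiv), DABCO (1 equiv), 1,4-dioxane, 25 °C
Reagents that add atoms: water, O
Why: Acid hydrolysis unmasks the aldehyde, which as an electron-poor alpha-oxygenated aldehyde undergoes a fast Morita–Baylis–Hillman reaction; the new C7 carbinol forms unselectively but is erased in step 8, and the short basic exposure limits epimerization at C8.

**Step 5**
Reactants: 11 (2Z)-3-methylpent-2-en-4-yn-1-ol
Product: 12 (2Z)-3-methylpent-2-en-4-ynal
Conditions: MnO2 (15 equiv), CH2Cl2, 25 °C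
Reagents that add atoms: none
Why: MnO2 oxidation of an allylic alcohol to the enal under neutral heterogeneous conditions that keep the Z geometry.

**Step 6**
Reactants: 12 (2Z)-3-methylpent-2-en-4-ynal
Product: 13 (3Z)-5,5-dimethoxy-3-methylpent-3-en-1-yne
Conditions: MeOSiMe3 (2.5 equiv), Me3SiOTf (2 mol %), CH2Cl2, −78 °C; pyridine quench
Reagents that add atoms: methoxytrimethylsilane, CO[Si](C)(C)C
Why: Noyori acetalization at −78 °C protects the aldehyde without Z/E isomerization, so the alkyne can be metalated and no free (Z)-enynol, which would cyclize onto the later ynone, is ever present.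

**Step 7**
Reactants: 10 methyl 2-{hydroxy[(2R,4R)-4-hydroxy-4-methyl-5-oxooxolan-2-yl]methyl}prop-2-enoate; 13 (3Z)-5,5-dimethoxy-3-methylpent-3-en-1-yne
Product: 15 methyl (4R,6R,10Z)-3,4,6-trihydroxy-12,12-dimethoxy-6,10-dimethyl-2-methylidene-7-oxododec-10-en-8-ynoate (both C3 epimers), via lithium acetylide 14 (not isolated)
Conditions: 13 (3.5 equiv), n-BuLi (3.3 equiv), THF, −78 °C; add 10, −78 °C, 1 h; AcOH, −78 °C; pH 7 buffer; crude used at once
Reagents that add atoms: none
Why: Lithium acetylide addition to a gamma-lactone stops at the tetrahedral lactolate at −78 °C and gives the ynone on quench; two equivalents deprotonate the hydroxyls, and the lactone carbonyl, activated by its alpha-oxygen, reacts faster than the hindered conjugated methyl ester; no stereocentre is touched.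

**Step 8**
Reactants: 15 methyl (4R,6R,10Z)-3,4,6-trihydroxy-12,12-dimethoxy-6,10-dimethyl-2-methylidene-7-oxododec-10-en-8-ynoate
Product: 17 methyl (2Z,4R,6R,10Z)-2-(bromomethyl)-4,6-dihydroxy-6,10-dimethyl-7,12-dioxododeca-2,10-dien-8-ynoate, via bromo acetal 16 (not isolated)
Conditions: NBS (1.3 equiv), Me2S (1.5 equiv), CH2Cl2, −20 → 0 °C; then 1 M HCl/THF (1:4), 0 °C
Reagents that add atoms: N-bromosuccinimide, O=C1CCC(=O)N1Br; water, O
Why: Corey–Kim-type activation of the allylic Baylis–Hillman hydroxyl followed by SN2′ attack of bromide gives the (Z)-2-(bromomethyl)enoate, removes the C7 centre and places C8 trans to the ester (no 8,12-lactonization), the non-allylic C8 and tertiary C10 hydroxyls being inert; dilute acid then hydrolyses the acetal to the Z enal.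

**Step 9**
Reactants: 17 methyl (2Z,4R,6R,10Z)-2-(bromomethyl)-4,6-dihydroxy-6,10-dimethyl-7,12-dioxododeca-2,10-dien-8-ynoate
Product: 20 (4Z,6R,7R,8R,10R)-8-hydroxy-3,10-epoxy-1-oxogermacra-2,4,11(13)-trien-12,6-olide, via macrocyclic hydroxy ester 18 (not isolated), via macrocyclic ynone lactone 19 (not isolated)
Conditions: CrCl2 (8 equiv), THF, 25 °C, addition of 17 over 8 h (final 2 mM); aq. NH4Cl work-up; crude, (Ph3P)AuNTf2 (5 mol %), toluene, 25 °C
Reagents that add atoms: none
Why: Proposed new method: CrCl2 inserts into the allylic C–Br bond and the 2-(methoxycarbonyl)allyl species of trivalent chromium adds through C7 to the tethered enal in a chair Zimmerman–Traxler transition state (Nozaki–Hiyama allylation, known intermolecularly for alpha-methylene-gamma-butyrolactones and for closing strained ten-membered rings), the equatorial gamma substituent giving the 6,7-anti (trans-lactone) relationship and the 8R carbinol, held with H8 eclipsing C7=C11 to avoid allylic strain so that C6 bonds anti to the C8–C9 bond, giving 6R,7R; the C6 chromium alkoxide lactonizes onto the methyl ester, and the ring then holds the C10 hydroxyl over C3 so that monovalent-gold-catalysed 5-endo-dig oxa-Michael addition (the known alpha′-hydroxy ynone to 3(2H)-furanone cyclization) closes the furanone transannularly with release of alkyne strain, the ynone standing in for the 10-hydroxy-1,3-dione of the biosynthesis and the free 8-hydroxyl being a poor leaving group that disfavours reductive 1,4-elimination.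

**Step 10**
Reactants: 20 (4Z,6R,7R,8R,10R)-8-hydroxy-3,10-epoxy-1-oxogermacra-2,4,11(13)-trien-12,6-olide; 21 angelic acid
Product: 23 15-deoxybudlein A, via mixed anhydride 22 (not isolated)
Conditions: 21 (3 equiv), 2,4,6-trichlorobenzoyl chloride (3 equiv), Et3N (6 equiv), toluene, 25 °C, 2 h; then 20, 75 °C
Reagents that add atoms: none
Why: Yamaguchi-type mixed-anhydride esterification without a nucleophilic catalyst acylates the only hydroxyl (C8) with retention at carbon and keeps the Z geometry of the angelate.

**Compound list**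
1 | 1,1-dimethoxypropan-2-one | CC(=O)C(OC)OC | starting material
2 | 3,3-dimethoxy-2-(trimethylsilyloxy)prop-1-ene | C=C(O[Si](C)(C)C)C(OC)OC | intermediate
3 | methyl pyruvate | CC(=O)C(=O)OC | starting material
4 | methyl (2R)-5,5-dimethoxy-2-methyl-4-oxo-2-(trimethylsilyloxy)pentanoate | COC(=O)[C@](C)(O[Si](C)(C)C)CC(=O)C(OC)OC | intermediate
5 | methyl (2R)-2-hydroxy-5,5-dimethoxy-2-methyl-4-oxopentanoate | COC(=O)[C@](C)(O)CC(=O)C(OC)OC | intermediate
6 | methyl (2R,4R)-2,4-dihydroxy-5,5-dimethoxy-2-methylpentanoate | COC(=O)[C@](C)(O)C[C@@H](O)C(OC)OC | intermediate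
7 | (3R,5R)-5-(dimethoxymethyl)-3-hydroxy-3-methyloxolan-2-one | COC(OC)[C@H]1C[C@@](C)(O)C(=O)O1 | intermediate
8 | methyl acrylate | C=CC(=O)OC | starting material
9 | (2R,4R)-4-hydroxy-4-methyl-5-oxooxolane-2-carbaldehyde | O=C[C@H]1C[C@@](C)(O)C(=O)O1 | intermediate
10 | methyl 2-{hydroxy[(2R,4R)-4-hydroxy-4-methyl-5-oxooxolan-2-yl]methyl}prop-2-enoate (both carbinol epimers) | C=C(C(=O)OC)C(O)[C@H]1C[C@@](C)(O)C(=O)O1 | intermediate
11 | (2Z)-3-methylpent-2-en-4-yn-1-ol | C#C/C(C)=C\CO | starting material
12 | (2Z)-3-methylpent-2-en-4-ynal | C#C/C(C)=C\C=O | intermediate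
13 | (3Z)-5,5-dimethoxy-3-methylpent-3-en-1-yne | C#C/C(C)=C\C(OC)OC | intermediate
14 | lithium (3Z)-5,5-dimethoxy-3-methylpent-3-en-1-yn-1-ide | [Li]C#C/C(C)=C\C(OC)OC | intermediate
15 | methyl (4R,6R,10Z)-3,4,6-trihydroxy-12,12-dimethoxy-6,10-dimethyl-2-methylidene-7-oxododec-10-en-8-ynoate (both C3 epimers) | C=C(C(=O)OC)C(O)[C@H](O)C[C@@](C)(O)C(=O)C#C/C(C)=C\C(OC)OC | intermediate
16 | methyl (2Z,4R,6R,10Z)-2-(bromomethyl)-4,6-dihydroxy-12,12-dimethoxy-6,10-dimethyl-7-oxododeca-2,10-dien-8-ynoate | COC(=O)/C(CBr)=C/[C@H](O)C[C@@](C)(O)C(=O)C#C/C(C)=C\C(OC)OC | intermediate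
17 | methyl (2Z,4R,6R,10Z)-2-(bromomethyl)-4,6-dihydroxy-6,10-dimethyl-7,12-dioxododeca-2,10-dien-8-ynoate | COC(=O)/C(CBr)=C/[C@H](O)C[C@@](C)(O)C(=O)C#C/C(C)=C\C=O | intermediate
18 | methyl (4Z,6R,7R,8R,10R)-6,8,10-trihydroxy-1-oxogermacra-4,11(13)-dien-2-yn-12-oate | C=C(C(=O)OC)[C@H]1[C@H](O)/C=C(/C)C#CC(=O)[C@](C)(O)C[C@H]1O | intermediate
19 | (4Z,6R,7R,8R,10R)-8,10-dihydroxy-1-oxogermacra-4,11(13)-dien-2-yn-12,6-olide | C=C1C(=O)O[C@@H]2/C=C(/C)C#CC(=O)[C@](C)(O)C[C@@H](O)[C@@H]12 | intermediate
20 | (4Z,6R,7R,8R,10R)-8-hydroxy-3,10-epoxy-1-oxogermacra-2,4,11(13)-trien-12,6-olide (8-O-deangeloyl-15-deoxybudlein A) | C=C1C(=O)O[C@@H]2/C=C(/C)C3=CC(=O)[C@@](C)(C[C@@H](O)[C@@H]12)O3 | intermediate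
21 | angelic acid ((2Z)-2-methylbut-2-enoic acid) | C/C=C(/C)C(=O)O | starting material
22 | (2Z)-2-methylbut-2-enoic 2,4,6-trichlorobenzoic anhydride | C/C=C(/C)C(=O)OC(=O)c1c(Cl)cc(Cl)cc1Cl | intermediate
23 | 15-deoxybudlein A | C=C1C(=O)O[C@@H]2/C=C(/C)C3=CC(=O)[C@@](C)(C[C@@H](OC(=O)/C(C)=C\C)[C@@H]12)O3 | target

**Step count and risks**
Total step count: 10. Longest linear sequence: 8 steps (steps 1, 2, 3, 4, 7, 8, 9, 10).

Most at risk is step 9. The strained enyne ring may close slowly, CrCl2 may attack the ynone, or the C6/C7 configuration may come out wrong. The fallback reverses the ring order and sets out from 17. (Ph3P)AuNTf2 in toluene first closes the furanone on the open chain to give the acyclic furanone bromo enal F1. CrCl2 in THF at high dilution then performs the allylation and lactonization on this preorganized, ynone-free substrate, and the route is rejoined at 20.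

Second is step 7. The acetylide may attack the acrylate ester, and the free C8 hydroxyl of 15 may lactonize onto the methyl ester before step 8. The fallback sets out from 10. Me3SiCl and imidazole give the bis(trimethylsilyl) ether F2. Compound 13 is lithiated and treated with BF3·OEt2 to give the lithium alkynyltrifluoroborate F3, which opens only the Lewis-acid-activated lactone of F2 at −78 °C to give the silylated ynone F4. Citric acid in methanol removes the silyl groups just before step 8, and the route is rejoined at 15.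

Third is step 4. The alpha-acyloxy aldehyde 9 may epimerize at C8 or hydrate and react slowly under the amine. The fallback sets out from 7, which is hydrolysed to 9 as before. The acrylate unit is then delivered without base by vinylalumination: methyl propiolate, DIBAL-H and N-methylmorpholine N-oxide in THF at 0 °C give the vinylalane F5, which adds to the aldehyde of 9 within minutes. The route is rejoined at 10.

**Further compounds**
F1 | step 9 | methyl (2Z,4R)-2-(bromomethyl)-4-hydroxy-5-{(2R)-2-methyl-3-oxo-5-[(2Z)-4-oxobut-2-en-2-yl]-2,3-dihydrofuran-2-yl}pent-2-enoate | COC(=O)/C(CBr)=C/[C@H](O)C[C@@]1(C)OC(=CC1=O)/C(C)=C\C=O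
F2 | step 7 | methyl 2-{[(2R,4R)-4-methyl-5-oxo-4-(trimethylsilyloxy)oxolan-2-yl](trimethylsilyloxy)methyl}prop-2-enoate | C=C(C(=O)OC)C(O[Si](C)(C)C)[C@H]1C[C@@](C)(O[Si](C)(C)C)C(=O)O1
F3 | step 7 | lithium trifluoro[(3Z)-5,5-dimethoxy-3-methylpent-3-en-1-yn-1-yl]borate | [Li+].F[B-](F)(F)C#C/C(C)=C\C(OC)OC
F4 | step 7 | methyl (4R,6R,10Z)-4-hydroxy-12,12-dimethoxy-6,10-dimethyl-2-methylidene-7-oxo-3,6-bis(trimethylsilyloxy)dodec-10-en-8-ynoate | C=C(C(=O)OC)C(O[Si](C)(C)C)[C@H](O)C[C@@](C)(O[Si](C)(C)C)C(=O)C#C/C(C)=C\C(OC)OC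
F5 | step 4 | methyl 2-[bis(2-methylpropyl)alumanyl]prop-2-enoate | C=C(C(=O)OC)[Al](CC(C)C)CC(C)C
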